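**Retrosynthetic overview**

1. Ring labels: ring A is the guaiacyl ring of the 3-benzyl group, ring B the lactone (O1, C2 carbonyl, C3, C4, C5), rings C and D the benzo and furan rings of the dihydrobenzofuran, ring E its 2-aryl group. Lappaol A ⇐ keto lactone 20 by turning a benzylic C=O into CH2 and removing three O-benzyl groups.
2. 20 ⇐ key step, ring B closed last by a formal [3+2] annulation that makes C4–C5 and C2–C3 together: a mixed diorganozinc carrying the intact CH2–O–C(=O) unit adds through CH2 to the β-carbon of (E)-enone 14, and the enolate so formed is C-acylated by the carbonate carbon.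
3. Enabling feature: the carbon that ends as the benzylic CH2 between ring A and C3 is carried as an aryl ketone C=O conjugated to the C=C whose carbons become C3 and C4. It polarises the alkene (CH2O to C4, C=O to C3), supplies the enolate at C3, and makes C3–H acidic so that the trans lactone is reached by equilibration.
4. 14 ⇐ cross-metathesis of 5-allyl-dihydrobenzofuran 10 with aryl vinyl ketone 13 (from O-benzylvanillin).
5. 10 ⇐ eugenol; ring D is formed first by enantioselective Rh-carbene C–H insertion, then C3 is epimerised to trans. Order of ring formation: ring D (step 4), then ring B (step 13); rings A, C and E are bought.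

Key step: step 13

Remark (assumption): Rh2(R-PTTL)4 in step 4 is taken to induce the configuration drawn; should it induce the opposite sense, its antipode is used. The phosphoramidite in step 13 is defined as the enantiomer that gives 19.
Remark (abbreviation): "Bf" in names stands for the (2S,3R)-3-[(benzyloxy)methyl]-2-[4-(benzyloxy)-3-methoxyphenyl]-7-methoxy-2,3-dihydro-1-benzofuran-5-yl group.

**Route**

Step 1
Reactants: 1 eugenol (4-allyl-2-methoxyphenol)
Product: 2 4-allyl-2-iodo-6-methoxyphenol
Conditions: NIS (1.05 equiv), DMF, 0 → 25 °C, dark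
Reagents that add atoms: N-iodosuccinimide, O=C1CCC(=O)N1I
Why: Electrophilic aromatic iodination goes to the only free position ortho to the phenol OH (para is blocked by allyl, the other ortho by OMe), and the phenol ring is far more nucleophilic than the isolated alkene.

Step 2
Reactants: 2 4-allyl-2-iodo-6-methoxyphenol; 3 [4-(benzyloxy)-3-methoxyphenyl]methanol
Product: 4 5-allyl-2-{[4-(benzyloxy)-3-methoxybenzyl]oxy}-1-iodo-3-methoxybenzene
Conditions: PPh3, DIAD, THF, 0 → 25 °C
Reagents that add atoms: none
Why: Mitsunobu etherification of an acidic phenol with a primary benzylic alcohol proceeds under neutral conditions that leave the aryl iodide, the allyl group and the acid-sensitive electron-rich benzyl ether intact.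

Step 3
Reactants: 4 the aryl iodide; 5 ethyl diazoacetate
Product: 6 ethyl 2-diazo-2-[5-allyl-2-{[4-(benzyloxy)-3-methoxybenzyl]oxy}-3-methoxyphenyl]acetate
Conditions: Pd(PPh3)4 (5 mol%), Ag2CO3 (0.5 equiv), Et3N, toluene, 25 °C
Reagents that add atoms: none
Why: Palladium-catalysed cross-coupling of an aryl iodide with the C–H bond of an acceptor diazo ester (oxidative addition to zerovalent palladium, silver-assisted deprotonative transfer of the diazo carbon, reductive elimination) should give the aryl diazoacetate with the diazo group retained at room temperature.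

Step 4
Reactants: 6 the aryl diazoacetate
Product: 7 ethyl (2S,3R)-5-allyl-2-[4-(benzyloxy)-3-methoxyphenyl]-7-methoxy-2,3-dihydro-1-benzofuran-3-carboxylate (2,3-cis)
Conditions: dirhodium tetrakis[N-phthaloyl-(R)-tert-leucinate], Rh2(R-PTTL)4 (1 mol%), toluene, −60 °C, slow addition of 6
Reagents that add atoms: none
Why: Intramolecular 1,5 C–H insertion of the donor/acceptor rhodium carbene into the electron-rich benzylic ether C–H closes ring D; the chiral carboxylate ligands select one enantiotopic benzylic hydrogen (setting C2 as S) and the concerted insertion gives the cis ester kinetically, while the remote allyl group can only react intermolecularly and is outpaced.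

Step 5
Reactants: 7 the cis ester
Product: 8 ethyl (2S,3S)-5-allyl-2-[4-(benzyloxy)-3-methoxyphenyl]-7-methoxy-2,3-dihydro-1-benzofuran-3-carboxylate (2,3-trans)
Conditions: NaOEt (0.3 equiv), EtOH, 25 °C
Reagents that add atoms: none
Why: Base-mediated epimerisation through the ester enolate inverts only C3 and should drive the strained cis isomer to the thermodynamically preferred trans ester, C2 carrying no acidic hydrogen.

Step 6
Reactants: 8 the trans ester
Product: 9 [(2S,3R)-5-allyl-2-[4-(benzyloxy)-3-methoxyphenyl]-7-methoxy-2,3-dihydro-1-benzofuran-3-yl]methanol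
Conditions: LiAlH4, THF, 0 °C; aq. NaOH work-up
Reagents that add atoms: none
Why: Hydride reduction of the ester to the primary alcohol touches neither the aryl ethers, the alkene nor a stereocentre (the descriptor at C3 changes only through the priority rules).

Step 7
Reactants: 9 the primary alcohol
Product: 10 (2S,3R)-5-allyl-3-[(benzyloxy)methyl]-2-[4-(benzyloxy)-3-methoxyphenyl]-7-methoxy-2,3-dihydro-1-benzofuran
Conditions: NaH, BnBr, n-Bu4NI (cat.), THF–DMF, 0 → 25 °C
Reagents that add atoms: benzyl bromide, BrCc1ccccc1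
Why: Williamson etherification masks the only protic group before the organozinc step with a group that leaves in the final hydrogenolysis.

Step 8
Reactants: 11 4-(benzyloxy)-3-methoxybenzaldehyde
Product: 12 1-[4-(benzyloxy)-3-methoxyphenyl]prop-2-en-1-ol (racemic)
Conditions: CH2=CHMgBr, THF, −78 → 0 °C; aq. NH4Cl
Reagents that add atoms: vinylmagnesium bromide, C=C[Mg]Br
Why: Grignard 1,2-addition to the aldehyde; the new carbinol centre is oxidised away in the next step.

Step 9
Reactants: 12 the allylic alcohol
Product: 13 1-[4-(benzyloxy)-3-methoxyphenyl]prop-2-en-1-one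
Conditions: activated MnO2 (excess), CH2Cl2, 25 °C; used at once
Reagents that add atoms: none
Why: MnO2 selectively oxidises the doubly activated (allylic and benzylic) alcohol to the aryl vinyl ketone under neutral conditions.

Step 10
Reactants: 10 the allyl dihydrobenzofuran; 13 the aryl vinyl ketone (2 equiv)
Product: 14 (E)-1-[4-(benzyloxy)-3-methoxyphenyl]-4-Bf-but-2-en-1-one
Conditions: second-generation Hoveyda–Grubbs catalyst RuCl2(H2IMes)(=CH–C6H4-2-O-i-Pr) (5 mol%), 1,4-benzoquinone (10 mol%), CH2Cl2, 40 °C
Reagents that add atoms: none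
Why: Olefin cross-metathesis of a reactive allylarene with an electron-poor vinyl ketone, which homodimerises slowly, should give the conjugated enone as the thermodynamically favoured E isomer; benzoquinone suppresses Ru–H migration of the double bond.

Step 11
Reactants: 15 chloromethyl isopropyl carbonate
Product: 16 iodomethyl isopropyl carbonate
Conditions: NaI, acetone, 40 °C
Reagents that add atoms: sodium iodide, [Na+].[I-]
Why: Finkelstein exchange at the activated α-oxygenated primary chloride, driven by precipitation of NaCl.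

Step 12
Reactants: 16 iodomethyl isopropyl carbonate
Product: 18 {[(isopropoxycarbonyl)oxy]methyl}[(trimethylsilyl)methyl]zinc, via alkylzinc iodide 17 (not isolated)
Conditions: Zn dust (2 equiv; activated with BrCH2CH2Br 4 mol% and Me3SiCl 1 mol%), THF, 10–15 °C; decanted from excess Zn; then Me3SiCH2Li (1.0 equiv, pentane), −78 → −30 °C; THF exchanged for toluene in vacuo, LiI filtered off under argon; used as the solution
Reagents that add atoms: zinc, [Zn]; (trimethylsilyl)methyllithium, [Li]C[Si](C)(C)C
Why: Oxidative insertion of activated zinc into the α-oxygenated primary C–I bond gives the alkylzinc iodide with the carbonate untouched, and low-temperature transmetalation of its Zn–I bond with Me3SiCH2Li, which is far faster than attack on the carbonate, gives the mixed diorganozinc in which the silylmethyl group serves as a non-transferable ligand; no stereocentre is formed.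

Step 13
Reactants: 14 the (E)-enone; 18 the mixed zinc reagent (2.0 equiv)
Product: 20 (3S,4R)-3-[4-(benzyloxy)-3-methoxybenzoyl]-4-(Bf-methyl)oxolan-2-one (3,4-trans), via zinc enolate 19 (not isolated)
Conditions: Cu(OTf)2 (5 mol%), BINOL-derived N,N-bis(1-phenylethyl)phosphoramidite (10 mol%; the diastereomer in which both 1-phenylethyl centres have the descriptor opposite to that of the BINOL axis, as the enantiomer that gives the (4R)-lactone), toluene, −30 °C; then LiOt-Bu (1.5 equiv), THF, −30 → 25 °C; aq. NH4Cl
Reagents that add atoms: none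
Why: Proposed new method: copper, reduced by the zinc reagent to the monovalent state and bound to the phosphoramidite, takes the oxygen-bearing CH2 group of 18 from zinc in preference to the non-transferable Me3SiCH2 group and adds it 1,4 to the enone (π-complex, β-cupration to a trivalent copper intermediate, reductive elimination), which forms C4–C5 and zinc enolate 19; LiOt-Bu then turns 19 into a more nucleophilic zincate enolate whose C3 attacks the carbonate carbonyl of its own side chain and expels isopropoxide, which forms C2–C3. The closest known reaction types are the copper-mediated conjugate addition of (acyloxymethyl)zinc reagents to enones, the copper-mediated selective transfer of the functionalised group from mixed alkyl(trimethylsilylmethyl)zincs, the copper–phosphoramidite-catalysed enantioselective conjugate addition of dialkylzincs to acyclic enones with trapping of the zinc enolate, and the Dieckmann-type C-acylation of ketone enolates by carbonates; what is new is their union in one reagent, so that the enolate is trapped by the donor's own carbonate. Ring B closes in the 5-exo-trig mode at the carbonate C=O, which is favoured over the seven-membered O-acylation, and the β-keto lactone is drained from all equilibria as its stabilised enolate. C4 (R) is set by the chiral ligand, which directs the CH2 group to the Re face of the enone β-carbon; C3 is set by thermodynamics, because the doubly activated C3–H equilibrates on protonation to the trans isomer with the aroyl and Bf-methyl groups on opposite faces. The step needs regioselectivity (CH2O to C4, C=O to C3), secured by the polarisation of the C=C by the aryl ketone; 1,4- over 1,2-addition, secured by the soft copper nucleophile; and a single enolate, secured because the ketone has no other α-hydrogen.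

Step 14
Reactants: 20 the keto lactone
Product: 21 (3S,4R)-3-{[4-(benzyloxy)-3-methoxyphenyl](hydroxy)methyl}-4-(Bf-methyl)oxolan-2-one (mixture of carbinol epimers)
Conditions: NaBH4, CeCl3·7H2O, MeOH–THF, −40 °C
Reagents that add atoms: none
Why: Luche-type 1,2-reduction of the aryl ketone is much faster than attack on the lactone at low temperature and removes the acidity of C3–H, so the trans arrangement is fixed; the carbinol configuration is irrelevant because that oxygen is removed next.

Step 15
Reactants: 21 the hydroxy lactone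
Product: 22 Lappaol A, (3R,4R)-3-(4-hydroxy-3-methoxybenzyl)-4-{[(2S,3R)-2-(4-hydroxy-3-methoxyphenyl)-3-(hydroxymethyl)-7-methoxy-2,3-dihydro-1-benzofuran-5-yl]methyl}oxolan-2-one
Conditions: H2 (1 atm), 10% Pd/C, EtOAc–AcOH (10:1), 25 °C
Reagents that add atoms: none
Why: Catalytic hydrogenolysis should cleave the three benzyl ethers and the benzylic C–OH bond (activated by the para-oxygenated ring A) while the lactone and the cyclic benzylic aryl ether of ring D persist under these mild conditions; no stereocentre is involved.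

**Compound list**

1 | eugenol | C=CCc1ccc(O)c(OC)c1 | starting material
2 | 4-allyl-2-iodo-6-methoxyphenol | C=CCc1cc(I)c(O)c(OC)c1 | intermediate
3 | [4-(benzyloxy)-3-methoxyphenyl]methanol | OCc1ccc(OCc2ccccc2)c(OC)c1 | starting material
4 | 5-allyl-2-{[4-(benzyloxy)-3-methoxybenzyl]oxy}-1-iodo-3-methoxybenzene | C=CCc1cc(I)c(OCc2ccc(OCc3ccccc3)c(OC)c2)c(OC)c1 | intermediate
5 | ethyl diazoacetate | CCOC(=O)C=[N+]=[N-] | starting material
6 | ethyl 2-diazo-2-[5-allyl-2-{[4-(benzyloxy)-3-methoxybenzyl]oxy}-3-methoxyphenyl]acetate | CCOC(=O)C(=[N+]=[N-])c1cc(CC=C)cc(OC)c1OCc1ccc(OCc2ccccc2)c(OC)c1 | intermediate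
7 | ethyl (2S,3R)-5-allyl-2-[4-(benzyloxy)-3-methoxyphenyl]-7-methoxy-2,3-dihydro-1-benzofuran-3-carboxylate (cis) | C=CCc1cc(OC)c2c(c1)[C@@H](C(=O)OCC)[C@@H](c1ccc(OCc3ccccc3)c(OC)c1)O2 | intermediate
8 | ethyl (2S,3S)-5-allyl-2-[4-(benzyloxy)-3-methoxyphenyl]-7-methoxy-2,3-dihydro-1-benzofuran-3-carboxylate (trans) | C=CCc1cc(OC)c2c(c1)[C@H](C(=O)OCC)[C@@H](c1ccc(OCc3ccccc3)c(OC)c1)O2 | intermediate
9 | [(2S,3R)-5-allyl-2-[4-(benzyloxy)-3-methoxyphenyl]-7-methoxy-2,3-dihydro-1-benzofuran-3-yl]methanol | C=CCc1cc(OC)c2c(c1)[C@H](CO)[C@@H](c1ccc(OCc3ccccc3)c(OC)c1)O2 | intermediate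
10 | (2S,3R)-5-allyl-3-[(benzyloxy)methyl]-2-[4-(benzyloxy)-3-methoxyphenyl]-7-methoxy-2,3-dihydro-1-benzofuran | C=CCc1cc(OC)c2c(c1)[C@H](COCc1ccccc1)[C@@H](c1ccc(OCc3ccccc3)c(OC)c1)O2 | intermediate
11 | 4-(benzyloxy)-3-methoxybenzaldehyde | O=Cc1ccc(OCc2ccccc2)c(OC)c1 | starting material
12 | 1-[4-(benzyloxy)-3-methoxyphenyl]prop-2-en-1-ol (racemic) | C=CC(O)c1ccc(OCc2ccccc2)c(OC)c1 | intermediate
13 | 1-[4-(benzyloxy)-3-methoxyphenyl]prop-2-en-1-one | C=CC(=O)c1ccc(OCc2ccccc2)c(OC)c1 | intermediate
14 | (E)-1-[4-(benzyloxy)-3-methoxyphenyl]-4-{(2S,3R)-3-[(benzyloxy)methyl]-2-[4-(benzyloxy)-3-methoxyphenyl]-7-methoxy-2,3-dihydro-1-benzofuran-5-yl}but-2-en-1-one | O=C(/C=C/Cc1cc(OC)c2c(c1)[C@H](COCc1ccccc1)[C@@H](c1ccc(OCc3ccccc3)c(OC)c1)O2)c1ccc(OCc2ccccc2)c(OC)c1 | intermediate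
15 | chloromethyl isopropyl carbonate | CC(C)OC(=O)OCCl | starting material
16 | iodomethyl isopropyl carbonate | CC(C)OC(=O)OCI | intermediate
17 | iodo{[(isopropoxycarbonyl)oxy]methyl}zinc (alkylzinc iodide) | CC(C)OC(=O)OC[Zn]I | intermediate
18 | {[(isopropoxycarbonyl)oxy]methyl}[(trimethylsilyl)methyl]zinc | CC(C)OC(=O)OC[Zn]C[Si](C)(C)C | intermediate
19 | zinc enolate of the (R)-configured conjugate adduct, still carrying the isopropyl carbonate and the silylmethyl group on zinc | CC(C)OC(=O)OC[C@@H](C=C(O[Zn]C[Si](C)(C)C)c1ccc(OCc2ccccc2)c(OC)c1)Cc1cc(OC)c2c(c1)[C@H](COCc1ccccc1)[C@@H](c1ccc(OCc3ccccc3)c(OC)c1)O2 | intermediate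
20 | (3S,4R)-3-[4-(benzyloxy)-3-methoxybenzoyl]-4-({(2S,3R)-3-[(benzyloxy)methyl]-2-[4-(benzyloxy)-3-methoxyphenyl]-7-methoxy-2,3-dihydro-1-benzofuran-5-yl}methyl)oxolan-2-one (trans) | O=C(c1ccc(OCc2ccccc2)c(OC)c1)[C@H]1C(=O)OC[C@@H]1Cc1cc(OC)c2c(c1)[C@H](COCc1ccccc1)[C@@H](c1ccc(OCc3ccccc3)c(OC)c1)O2 | intermediate
21 | (3S,4R)-3-{[4-(benzyloxy)-3-methoxyphenyl](hydroxy)methyl}-4-({(2S,3R)-3-[(benzyloxy)methyl]-2-[4-(benzyloxy)-3-methoxyphenyl]-7-methoxy-2,3-dihydro-1-benzofuran-5-yl}methyl)oxolan-2-one (carbinol epimers) | OC(c1ccc(OCc2ccccc2)c(OC)c1)[C@H]1C(=O)OC[C@@H]1Cc1cc(OC)c2c(c1)[C@H](COCc1ccccc1)[C@@H](c1ccc(OCc3ccccc3)c(OC)c1)O2 | intermediate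
22 | Lappaol A | COc1cc(C[C@H]2C(=O)OC[C@@H]2Cc2cc(OC)c3c(c2)[C@H](CO)[C@@H](c2ccc(O)c(OC)c2)O3)ccc1O | target

**Step count and risks**

Total step count: 15. Longest linear sequence: 11 steps (steps 1–7, 10, 13, 14, 15).

Steps most likely to fail:

1. Step 13 (bears the label). Transfer of the oxygen-bearing CH2 group from zinc to copper may be slower than uncatalysed background addition or than transfer of the silylmethyl group, which would erode facial selectivity and conversion. Closure of the enolate onto the carbonate may also stall, so that the open-chain adduct is simply protonated. The fallback uses known chemistry only, sets out from 10 and returns to the route at 22. [2+2] Cycloaddition of 10 with dichloroketene (Cl3CCOCl, Zn–Cu couple, Et2O) should give the 2,2-dichloro-3-(Bf-methyl)cyclobutanone F1. Dechlorination (Zn, NH4Cl, MeOH) gives the prochiral 3-(Bf-methyl)cyclobutanone F2. Catalytic enantioselective Baeyer–Villiger desymmetrisation (chiral BINOL-derived phosphoric acid, aq. H2O2, CHCl3, −40 °C) gives (R)-4-(Bf-methyl)oxolan-2-one F3. Alcohol 3 is converted with PBr3 into 4-(benzyloxy)-3-methoxybenzyl bromide F4. Alkylation of the lithium enolate of F3 (LiN(SiMe3)2, THF, −78 °C) with F4 anti to the C4 substituent gives tri-O-benzyl Lappaol A F5, and hydrogenolysis (H2, 10% Pd/C, EtOAc) gives 22.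

2. Step 3. Loss of dinitrogen from the diazo ester at palladium (carbene dimerisation) and slow oxidative addition at the hindered, electron-rich C–I bond may outrun the coupling. The fallback sets out from 4 and returns at 6. Palladium-catalysed coupling of 4 with the Reformatsky reagent BrZnCH2CO2Et (Pd(dba)2, P(t-Bu)3, THF, 25 °C) should give ethyl 2-[5-allyl-2-{[4-(benzyloxy)-3-methoxybenzyl]oxy}-3-methoxyphenyl]acetate F6. Regitz diazo transfer (4-acetamidobenzenesulfonyl azide, DBU, MeCN) then gives 6.

3. Step 15. Cleavage of the benzylic C–OH bond and of the primary benzyl ether may lag so far behind aryl ether debenzylation that the prolonged, acid-assisted exposure opens ring D at its benzylic C2–O bond. The fallback sets out from 21 and returns at 22, with the oxygen removed by a radical path before a short, neutral debenzylation. Acylation of 21 with PhOC(S)Cl (pyridine, DMAP, CH2Cl2) gives the O-phenyl thionocarbonate F7. Barton–McCombie deoxygenation (Bu3SnH, AIBN, toluene, 80 °C) gives tri-O-benzyl Lappaol A F5, and hydrogenolysis in neutral EtOAc (H2, 10% Pd/C) gives 22.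

**Further compounds**

F1 | step 13 | 2,2-dichloro-3-({(2S,3R)-3-[(benzyloxy)methyl]-2-[4-(benzyloxy)-3-methoxyphenyl]-7-methoxy-2,3-dihydro-1-benzofuran-5-yl}methyl)cyclobutan-1-one (both epimers at the cyclobutane carbon) | O=C1CC(Cc2cc(OC)c3c(c2)[C@H](COCc2ccccc2)[C@@H](c2ccc(OCc4ccccc4)c(OC)c2)O3)C1(Cl)Cl
F2 | step 13 | 3-({(2S,3R)-3-[(benzyloxy)methyl]-2-[4-(benzyloxy)-3-methoxyphenyl]-7-methoxy-2,3-dihydro-1-benzofuran-5-yl}methyl)cyclobutan-1-one | O=C1CC(Cc2cc(OC)c3c(c2)[C@H](COCc2ccccc2)[C@@H](c2ccc(OCc4ccccc4)c(OC)c2)O3)C1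
F3 | step 13 | (R)-4-({(2S,3R)-3-[(benzyloxy)methyl]-2-[4-(benzyloxy)-3-methoxyphenyl]-7-methoxy-2,3-dihydro-1-benzofuran-5-yl}methyl)oxolan-2-one | O=C1C[C@@H](Cc2cc(OC)c3c(c2)[C@H](COCc2ccccc2)[C@@H](c2ccc(OCc4ccccc4)c(OC)c2)O3)CO1
F4 | step 13 | 4-(benzyloxy)-3-methoxybenzyl bromide | BrCc1ccc(OCc2ccccc2)c(OC)c1
F5 | step 13 | tri-O-benzyl Lappaol A, (3R,4R)-3-[4-(benzyloxy)-3-methoxybenzyl]-4-({(2S,3R)-3-[(benzyloxy)methyl]-2-[4-(benzyloxy)-3-methoxyphenyl]-7-methoxy-2,3-dihydro-1-benzofuran-5-yl}methyl)oxolan-2-one | COc1cc(C[C@H]2C(=O)OC[C@@H]2Cc2cc(OC)c3c(c2)[C@H](COCc2ccccc2)[C@@H](c2ccc(OCc4ccccc4)c(OC)c2)O3)ccc1OCc1ccccc1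
F6 | step 3 | ethyl 2-[5-allyl-2-{[4-(benzyloxy)-3-methoxybenzyl]oxy}-3-methoxyphenyl]acetate | CCOC(=O)Cc1cc(CC=C)cc(OC)c1OCc1ccc(OCc2ccccc2)c(OC)c1
F7 | step 15 | O-phenyl thionocarbonate of 21 at the benzylic carbinol (carbinol epimers) | S=C(Oc1ccccc1)OC(c1ccc(OCc2ccccc2)c(OC)c1)[C@H]1C(=O)OC[C@@H]1Cc1cc(OC)c2c(c1)[C@H](COCc1ccccc1)[C@@H](c1ccc(OCc3ccccc3)c(OC)c1)O2
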